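## Retrosynthetic overview

1. The C8 ester is cut last: the O6-silylated ring alcohol plus O-silylated p-coumaric acid (Steglich esterification, then desilylation).
2. The only ring, the ten-membered carbocycle, is closed late at C2–C3 by intramolecular alkylation of an allylic sulfone anion with an allylic bromide; the sulfone and the O8 benzoate are then removed reductively.
3. The C6 carbinol and the O6/O8 differentiation come from an anti-selective Evans–Tishchenko reduction of an acyclic β-hydroxy enone.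
4. C5–C6 is made by adding an E-alkenyllithium (from a Negishi-derived iodoalkene) to a Weinreb amide.
5. The key C7–C8 bond comes from an intermolecular Evans syn-aldol of (R)-N-isovaleryl-4-benzyloxazolidinone with an (E)-β,γ-unsaturated aldehyde, which sets C7 and C8.

Assumption: locants C1–C10 in the text are the ring positions of the target (C4 and C10 carry methyl, C6 the free OH, C7 the isopropyl, C8 the ester oxygen); carbon building blocks are numbered as compounds, ordinary reagents are given by name and SMILES in their step; TBS = tert-butyl(dimethyl)silyl, PMB = 4-methoxybenzyl.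

## Route

Step 1
Reactants: 1 but-3-yn-1-ol
Product: 2 1-[(but-3-yn-1-yloxy)methyl]-4-methoxybenzene
Conditions: NaH, 4-methoxybenzyl chloride, Bu4NI (cat.), THF, 0 °C to rt
Reagents that add atoms: 4-methoxybenzyl chloride, COc1ccc(CCl)cc1
Why: Williamson etherification masks the future C8 oxygen as a PMB ether that survives the organoaluminium step and is later removed oxidatively beside a silyl ether.

Step 2
Reactants: 2 1-[(but-3-yn-1-yloxy)methyl]-4-methoxybenzene
Product: 5 (2E)-5-(PMB-oxy)-3-methylpent-2-en-1-ol, via alkenyldimethylalane 3 (not isolated), via lithium alkenyl(butyl)dimethylalanate 4 (not isolated)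
Conditions: Me3Al, Cp2ZrCl2 (20 mol%), CH2Cl2, 0 °C to rt; n-BuLi, THF, −78 °C; (CH2O)n, −78 °C to rt; aq. HCl
Reagents that add atoms: trimethylaluminium, C[Al](C)C; paraformaldehyde (as formaldehyde), C=O
Why: Negishi zirconium-catalysed carboalumination adds methyl and aluminium syn across the terminal alkyne and the alanate is hydroxymethylated with retention, which fixes the E geometry of the future C1=C10 alkene.

Step 3
Reactants: 5 (2E)-5-(PMB-oxy)-3-methylpent-2-en-1-ol
Product: 6 tert-butyl{[(2E)-5-(PMB-oxy)-3-methylpent-2-en-1-yl]oxy}dimethylsilane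
Conditions: TBSCl, imidazole, CH2Cl2, rt
Reagents that add atoms: tert-butyl(chloro)dimethylsilane, CC(C)(C)[Si](C)(C)Cl
Why: Standard silylation protects the allylic (future C2) hydroxyl orthogonally to the PMB ether.

Step 4
Reactants: 6 tert-butyl{[(2E)-5-(PMB-oxy)-3-methylpent-2-en-1-yl]oxy}dimethylsilane
Product: 7 (3E)-5-(TBS-oxy)-3-methylpent-3-en-1-ol
Conditions: DDQ, CH2Cl2/H2O (18:1), 0 °C
Reagents that add atoms: none
Why: Oxidative PMB cleavage by DDQ frees only the homoallylic hydroxyl and leaves the TBS ether and the alkene untouched.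

Step 5
Reactants: 7 (3E)-5-(TBS-oxy)-3-methylpent-3-en-1-ol
Product: 8 (3E)-5-(TBS-oxy)-3-methylpent-3-enal
Conditions: Dess–Martin periodinane, pyridine, CH2Cl2, 0 °C; used crude at once
Reagents that add atoms: none
Why: Pyridine-buffered Dess–Martin oxidation is mild and non-basic enough to give the β,γ-unsaturated aldehyde without moving the alkene into conjugation.

Step 6
Reactants: 9 (4R)-4-benzyl-1,3-oxazolidin-2-one; 10 3-methylbutanoyl chloride
Product: 11 (4R)-4-benzyl-3-(3-methylbutanoyl)-1,3-oxazolidin-2-one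
Conditions: Et3N, DMAP (cat.), CH2Cl2, 0 °C to rt
Reagents that add atoms: none
Why: DMAP-catalysed N-acylation attaches the isovaleryl unit (future C6, C7 and isopropyl) to the chiral auxiliary.

Step 7
Reactants: 11 (4R)-4-benzyl-3-(3-methylbutanoyl)-1,3-oxazolidin-2-one; 8 (3E)-5-(TBS-oxy)-3-methylpent-3-enal
Product: 13 (4R)-4-benzyl-3-[(2R,3S,5E)-7-(TBS-oxy)-3-hydroxy-5-methyl-2-(propan-2-yl)hept-5-enoyl]-1,3-oxazolidin-2-one, via (Z)-dibutylboron enolate 12 (not isolated)
Conditions: Bu2BOTf, Et3N, CH2Cl2, −78 to 0 °C; 8, −78 to 0 °C; pH 7 buffer, MeOH, H2O2, 0 °C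
Reagents that add atoms: none
Why: In this Evans syn-aldol the Z-boron enolate reacts through a Zimmerman–Traxler chair on the face opposite the benzyl group, which forms the key C7–C8 bond between the two fragments and sets C7 (2R) and C8 (3S) together.

Step 8
Reactants: 13 the aldol adduct
Product: 14 (2R,3S,5E)-7-(TBS-oxy)-3-hydroxy-N-methoxy-N,5-dimethyl-2-(propan-2-yl)hept-5-enamide
Conditions: MeNHOMe·HCl, AlMe3, CH2Cl2, −20 to 0 °C; cold aq. HCl
Reagents that add atoms: N,O-dimethylhydroxylamine hydrochloride, CNOC.Cl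
Why: Weinreb transamination by the aluminium amide, assisted by the free β-hydroxyl, exchanges the auxiliary for the N-methoxy-N-methylamide without epimerising C7.

Step 9
Reactants: 15 prop-2-yn-1-ol
Product: 17 (2E)-3-iodo-2-methylprop-2-en-1-ol, via dimethylaluminium alkoxide alkenylalane 16 (not isolated)
Conditions: Me3Al, Cp2ZrCl2 (25 mol%), CH2Cl2, 0 °C to rt; I2, THF, −30 to 0 °C; aq. K2CO3
Reagents that add atoms: trimethylaluminium, C[Al](C)C; iodine, [I][I]
Why: Negishi carboalumination (syn) followed by iodinolysis with retention gives the E-iodoalkene that carries the C4 methyl and the C4=C5 geometry.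

Step 10
Reactants: 17 (2E)-3-iodo-2-methylprop-2-en-1-ol
Product: 18 1-({[(2E)-3-iodo-2-methylprop-2-en-1-yl]oxy}methyl)-4-methoxybenzene
Conditions: NaH, 4-methoxybenzyl chloride, Bu4NI (cat.), THF, 0 °C to rt
Reagents that add atoms: 4-methoxybenzyl chloride, COc1ccc(CCl)cc1
Why: Williamson etherification gives a C3–O protecting group that tolerates t-BuLi at −78 °C and is later removed by DDQ beside silyl ethers, a benzoate and a sulfone.

Step 11
Reactants: 14 the Weinreb amide; 18 the iodoalkene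
Product: 20 (2E,5R,6S,8E)-10-(TBS-oxy)-6-hydroxy-1-(PMB-oxy)-2,8-dimethyl-5-(propan-2-yl)deca-2,8-dien-4-one, via alkenyllithium 19 (not isolated)
Conditions: 18 (3 equiv), t-BuLi (6 equiv), Et2O, −78 °C; 14, THF, −78 to −20 °C; aq. NH4Cl
Reagents that add atoms: none
Why: Iodine–lithium exchange proceeds with retention of alkene geometry and the Weinreb amide acylates the alkenyllithium only once through its chelated tetrahedral intermediate (one equivalent is spent on the hydroxyl), forming C5–C6 without touching C7.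

Step 12
Reactants: 20 the β-hydroxy enone
Product: 21 (2E,4S,5S,6S,8E)-10-(TBS-oxy)-4-hydroxy-1-(PMB-oxy)-2,8-dimethyl-5-(propan-2-yl)deca-2,8-dien-6-yl benzoate
Conditions: PhCHO (6 equiv), SmI2 (30 mol%, premixed with PhCHO), THF, −10 °C
Reagents that add atoms: benzaldehyde, O=Cc1ccccc1
Why: In this Evans–Tishchenko reduction the benzaldehyde hemiacetal bound to trivalent samarium delivers hydride intramolecularly through a chair-like bicyclic transition state, which sets C6 (S) 1,3-anti to O8 and leaves O8 as the benzoate in a pure addition with no co-product.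

Step 13
Reactants: 21 the hydroxy benzoate
Product: 22 (2E,4S,5R,6S,8E)-4,10-bis(TBS-oxy)-1-(PMB-oxy)-2,8-dimethyl-5-(propan-2-yl)deca-2,8-dien-6-yl benzoate
Conditions: TBSOTf, 2,6-lutidine, CH2Cl2, −78 to 0 °C
Reagents that add atoms: tert-butyl(dimethyl)silyl trifluoromethanesulfonate, CC(C)(C)[Si](C)(C)OS(=O)(=O)C(F)(F)F
Why: Silylation with the reactive triflate caps the hindered C6 hydroxyl, so the benzoate cannot migrate and O6 stays distinct from O8 to the end.

Step 14
Reactants: 22 the bis-silyl ether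
Product: 23 (2E,5S,6R,7S,8E)-7-(TBS-oxy)-1-hydroxy-10-(PMB-oxy)-3,9-dimethyl-6-(propan-2-yl)deca-2,8-dien-5-yl benzoate
Conditions: CSA (10 mol%), MeOH/CH2Cl2, 0 °C
Reagents that add atoms: none
Why: Acid-catalysed methanolysis cleaves the unhindered primary TBS ether at C2 much faster than the hindered secondary one at C6.

Step 15
Reactants: 23 the allylic alcohol
Product: 25 (2E,5S,6R,7S,8E)-1-(benzenesulfonyl)-7-(TBS-oxy)-10-(PMB-oxy)-3,9-dimethyl-6-(propan-2-yl)deca-2,8-dien-5-yl benzoate, via allylic methanesulfonate 24 (not isolated)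
Conditions: MsCl, Et3N, CH2Cl2, −40 °C; PhSO2Na, Bu4NI (cat.), DMF, 0 °C to rt
Reagents that add atoms: sodium benzenesulfinate, [Na+].[O-]S(=O)c1ccccc1
Why: Mesylation and SN2 S-alkylation of the sulfinate at the primary allylic carbon install the anion-stabilising sulfone at C2 with the C1=C10 alkene unchanged.

Step 16
Reactants: 25 the sulfone
Product: 26 (2E,4S,5R,6S,8E)-10-(benzenesulfonyl)-4-(TBS-oxy)-1-hydroxy-2,8-dimethyl-5-(propan-2-yl)deca-2,8-dien-6-yl benzoate
Conditions: DDQ, CH2Cl2/pH 7 buffer, 0 °C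
Reagents that add atoms: none
Why: Oxidative PMB cleavage frees the C3 hydroxyl while sulfone, benzoate, silyl ether and both trisubstituted alkenes are inert to DDQ.

Step 17
Reactants: 26 the hydroxy sulfone
Product: 27 (2E,4S,5R,6S,8E)-10-(benzenesulfonyl)-1-bromo-4-(TBS-oxy)-2,8-dimethyl-5-(propan-2-yl)deca-2,8-dien-6-yl benzoate
Conditions: CBr4, PPh3, CH2Cl2, −20 to 0 °C
Reagents that add atoms: carbon tetrabromide, BrC(Br)(Br)Br
Why: The Appel reaction turns the primary allylic alcohol into the bromide by SN2 under neutral conditions that leave the acidic sulfone and the ester alone.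

Step 18
Reactants: 27 the bromo sulfone
Product: 28 (1S,3E,7E,9S,10R)-5-(benzenesulfonyl)-9-(TBS-oxy)-3,7-dimethyl-10-(propan-2-yl)cyclodeca-3,7-dien-1-yl benzoate (both C5 epimers)
Conditions: KN(SiMe3)2 (1.2 equiv), THF (2 mM), −78 to −20 °C
Reagents that add atoms: none
Why: Intramolecular alkylation of the sulfonyl-stabilised allyl anion at its α-carbon by the primary allylic bromide under high dilution closes the ten-membered ring at C2–C3 with both E alkenes preset; the benzoate is safe because attack on it would need a seven-membered ring holding an E alkene, and the new sulfone-bearing centre is removed in the next step.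

Step 19
Reactants: 28 the ring sulfone
Product: 29 (1S,3E,7E,9S,10R)-9-(TBS-oxy)-3,7-dimethyl-10-(propan-2-yl)cyclodeca-3,7-dien-1-ol
Conditions: LiBHEt3 (6 equiv), PdCl2(dppp) (10 mol%; dppp = Ph2P(CH2)3PPh2), THF, 0 °C to rt
Reagents that add atoms: none
Why: Palladium-catalysed reductive desulfonylation (zerovalent palladium, formed in situ from the divalent precatalyst, ionises the allylic sulfone and hydride is delivered to the less substituted C2 terminus of the π-allyl complex) keeps the C1=C10 alkene in place, while excess hydride cleaves the benzoate and the resulting alkoxide is held as its triethylborate so the silyl group does not migrate.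

Step 20
Reactants: 30 (2E)-3-(4-hydroxyphenyl)prop-2-enoic acid
Product: 32 (2E)-3-[4-(TBS-oxy)phenyl]prop-2-enoic acid, via bis-silylated coumarate 31 (not isolated)
Conditions: TBSCl (2.5 equiv), imidazole, DMF, rt; AcOH/THF/H2O, rt
Reagents that add atoms: tert-butyl(chloro)dimethylsilane, CC(C)(C)[Si](C)(C)Cl
Why: Exhaustive silylation followed by mild hydrolysis of the labile silyl ester leaves the phenol protected and the acid free.

Step 21
Reactants: 29 the ring alcohol; 32 the protected acid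
Product: 33 (1S,3E,7E,9S,10R)-9-(TBS-oxy)-3,7-dimethyl-10-(propan-2-yl)cyclodeca-3,7-dien-1-yl (2E)-3-[4-(TBS-oxy)phenyl]prop-2-enoate
Conditions: DCC, DMAP, CH2Cl2, 0 °C to rt
Reagents that add atoms: none
Why: Steglich esterification acylates the only free hydroxyl (O8) with retention at C8 under neutral conditions that the acid-sensitive diene tolerates.

Step 22
Reactants: 33 the bis-silyl ester
Product: 34 (1S,3E,7E,9S,10S)-9-hydroxy-3,7-dimethyl-10-(propan-2-yl)cyclodeca-3,7-dien-1-yl (2E)-3-(4-hydroxyphenyl)prop-2-enoate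
Conditions: HF·pyridine, pyridine, THF, 0 °C to rt
Reagents that add atoms: none
Why: Pyridine-buffered fluoride desilylation removes the aryl and the secondary silyl ether without base-induced acyl migration from O8 to O6 and without acid-induced transannular cyclisation of the diene.

## Compound list

1 | but-3-yn-1-ol | C#CCCO | starting material
2 | 1-[(but-3-yn-1-yloxy)methyl]-4-methoxybenzene | C#CCCOCc1ccc(OC)cc1 | intermediate
3 | dimethyl[(1E)-4-(PMB-oxy)-2-methylbut-1-en-1-yl]alane | C[Al](C)/C=C(C)/CCOCc1ccc(OC)cc1 | intermediate (not isolated)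
4 | lithium butyl(dimethyl)[(1E)-4-(PMB-oxy)-2-methylbut-1-en-1-yl]alanate | [Li+].CCCC[Al-](C)(C)/C=C(C)/CCOCc1ccc(OC)cc1 | intermediate (not isolated)
5 | (2E)-5-(PMB-oxy)-3-methylpent-2-en-1-ol | OC/C=C(C)/CCOCc1ccc(OC)cc1 | intermediate
6 | tert-butyl{[(2E)-5-(PMB-oxy)-3-methylpent-2-en-1-yl]oxy}dimethylsilane | CC(C)(C)[Si](C)(C)OC/C=C(C)/CCOCc1ccc(OC)cc1 | intermediate
7 | (3E)-5-(TBS-oxy)-3-methylpent-3-en-1-ol | CC(C)(C)[Si](C)(C)OC/C=C(C)/CCO | intermediate
8 | (3E)-5-(TBS-oxy)-3-methylpent-3-enal | CC(C)(C)[Si](C)(C)OC/C=C(C)/CC=O | intermediate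
9 | (4R)-4-benzyl-1,3-oxazolidin-2-one | O=C1N[C@H](Cc2ccccc2)CO1 | starting material
10 | 3-methylbutanoyl chloride | CC(C)CC(=O)Cl | starting material
11 | (4R)-4-benzyl-3-(3-methylbutanoyl)-1,3-oxazolidin-2-one | CC(C)CC(=O)N1[C@H](Cc2ccccc2)COC1=O | intermediate
12 | (4R)-4-benzyl-3-{(1Z)-1-[(dibutylboranyl)oxy]-3-methylbut-1-en-1-yl}-1,3-oxazolidin-2-one | CCCCB(CCCC)O/C(=C\C(C)C)N1[C@H](Cc2ccccc2)COC1=O | intermediate (not isolated)
13 | (4R)-4-benzyl-3-[(2R,3S,5E)-7-(TBS-oxy)-3-hydroxy-5-methyl-2-(propan-2-yl)hept-5-enoyl]-1,3-oxazolidin-2-one | O=C(N1[C@H](Cc2ccccc2)COC1=O)[C@H](C(C)C)[C@@H](O)C/C(C)=C/CO[Si](C)(C)C(C)(C)C | intermediate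
14 | (2R,3S,5E)-7-(TBS-oxy)-3-hydroxy-N-methoxy-N,5-dimethyl-2-(propan-2-yl)hept-5-enamide | CON(C)C(=O)[C@H](C(C)C)[C@@H](O)C/C(C)=C/CO[Si](C)(C)C(C)(C)C | intermediate
15 | prop-2-yn-1-ol | C#CCO | starting material
16 | dimethylaluminium (2E)-3-(dimethylalumanyl)-2-methylprop-2-en-1-olate | C[Al](C)OC/C(C)=C/[Al](C)C | intermediate (not isolated)
17 | (2E)-3-iodo-2-methylprop-2-en-1-ol | OC/C(C)=C/I | intermediate
18 | 1-({[(2E)-3-iodo-2-methylprop-2-en-1-yl]oxy}methyl)-4-methoxybenzene | COc1ccc(COC/C(C)=C/I)cc1 | intermediate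
19 | [(1E)-3-(PMB-oxy)-2-methylprop-1-en-1-yl]lithium | COc1ccc(COC/C(C)=C/[Li])cc1 | intermediate (not isolated)
20 | (2E,5R,6S,8E)-10-(TBS-oxy)-6-hydroxy-1-(PMB-oxy)-2,8-dimethyl-5-(propan-2-yl)deca-2,8-dien-4-one | COc1ccc(COC/C(C)=C/C(=O)[C@H](C(C)C)[C@@H](O)C/C(C)=C/CO[Si](C)(C)C(C)(C)C)cc1 | intermediate
21 | (2E,4S,5S,6S,8E)-10-(TBS-oxy)-4-hydroxy-1-(PMB-oxy)-2,8-dimethyl-5-(propan-2-yl)deca-2,8-dien-6-yl benzoate | COc1ccc(COC/C(C)=C/[C@H](O)[C@H](C(C)C)[C@@H](OC(=O)c2ccccc2)C/C(C)=C/CO[Si](C)(C)C(C)(C)C)cc1 | intermediate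
22 | (2E,4S,5R,6S,8E)-4,10-bis(TBS-oxy)-1-(PMB-oxy)-2,8-dimethyl-5-(propan-2-yl)deca-2,8-dien-6-yl benzoate | COc1ccc(COC/C(C)=C/[C@H](O[Si](C)(C)C(C)(C)C)[C@H](C(C)C)[C@@H](OC(=O)c2ccccc2)C/C(C)=C/CO[Si](C)(C)C(C)(C)C)cc1 | intermediate
23 | (2E,5S,6R,7S,8E)-7-(TBS-oxy)-1-hydroxy-10-(PMB-oxy)-3,9-dimethyl-6-(propan-2-yl)deca-2,8-dien-5-yl benzoate | COc1ccc(COC/C(C)=C/[C@H](O[Si](C)(C)C(C)(C)C)[C@H](C(C)C)[C@@H](OC(=O)c2ccccc2)C/C(C)=C/CO)cc1 | intermediate
24 | (2E,5S,6R,7S,8E)-7-(TBS-oxy)-1-[(methanesulfonyl)oxy]-10-(PMB-oxy)-3,9-dimethyl-6-(propan-2-yl)deca-2,8-dien-5-yl benzoate | COc1ccc(COC/C(C)=C/[C@H](O[Si](C)(C)C(C)(C)C)[C@H](C(C)C)[C@@H](OC(=O)c2ccccc2)C/C(C)=C/COS(C)(=O)=O)cc1 | intermediate (not isolated)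
25 | (2E,5S,6R,7S,8E)-1-(benzenesulfonyl)-7-(TBS-oxy)-10-(PMB-oxy)-3,9-dimethyl-6-(propan-2-yl)deca-2,8-dien-5-yl benzoate | COc1ccc(COC/C(C)=C/[C@H](O[Si](C)(C)C(C)(C)C)[C@H](C(C)C)[C@@H](OC(=O)c2ccccc2)C/C(C)=C/CS(=O)(=O)c2ccccc2)cc1 | intermediate
26 | (2E,4S,5R,6S,8E)-10-(benzenesulfonyl)-4-(TBS-oxy)-1-hydroxy-2,8-dimethyl-5-(propan-2-yl)deca-2,8-dien-6-yl benzoate | OC/C(C)=C/[C@H](O[Si](C)(C)C(C)(C)C)[C@H](C(C)C)[C@@H](OC(=O)c1ccccc1)C/C(C)=C/CS(=O)(=O)c1ccccc1 | intermediate
27 | (2E,4S,5R,6S,8E)-10-(benzenesulfonyl)-1-bromo-4-(TBS-oxy)-2,8-dimethyl-5-(propan-2-yl)deca-2,8-dien-6-yl benzoate | BrC/C(C)=C/[C@H](O[Si](C)(C)C(C)(C)C)[C@H](C(C)C)[C@@H](OC(=O)c1ccccc1)C/C(C)=C/CS(=O)(=O)c1ccccc1 | intermediate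
28 | (1S,3E,7E,9S,10R)-5-(benzenesulfonyl)-9-(TBS-oxy)-3,7-dimethyl-10-(propan-2-yl)cyclodeca-3,7-dien-1-yl benzoate (C5 epimers) | C/C1=C\[C@H](O[Si](C)(C)C(C)(C)C)[C@H](C(C)C)[C@@H](OC(=O)c2ccccc2)C/C(C)=C/C(S(=O)(=O)c2ccccc2)C1 | intermediate
29 | (1S,3E,7E,9S,10R)-9-(TBS-oxy)-3,7-dimethyl-10-(propan-2-yl)cyclodeca-3,7-dien-1-ol | C/C1=C\[C@H](O[Si](C)(C)C(C)(C)C)[C@H](C(C)C)[C@@H](O)C/C(C)=C/CC1 | intermediate
30 | (2E)-3-(4-hydroxyphenyl)prop-2-enoic acid (p-coumaric acid) | OC(=O)/C=C/c1ccc(O)cc1 | starting material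
31 | tert-butyl(dimethyl)silyl (2E)-3-[4-(TBS-oxy)phenyl]prop-2-enoate | CC(C)(C)[Si](C)(C)OC(=O)/C=C/c1ccc(O[Si](C)(C)C(C)(C)C)cc1 | intermediate (not isolated)
32 | (2E)-3-[4-(TBS-oxy)phenyl]prop-2-enoic acid | OC(=O)/C=C/c1ccc(O[Si](C)(C)C(C)(C)C)cc1 | intermediate
33 | (1S,3E,7E,9S,10R)-9-(TBS-oxy)-3,7-dimethyl-10-(propan-2-yl)cyclodeca-3,7-dien-1-yl (2E)-3-[4-(TBS-oxy)phenyl]prop-2-enoate | C/C1=C\[C@H](O[Si](C)(C)C(C)(C)C)[C@H](C(C)C)[C@@H](OC(=O)/C=C/c2ccc(O[Si](C)(C)C(C)(C)C)cc2)C/C(C)=C/CC1 | intermediate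
34 | (1S,3E,7E,9S,10S)-9-hydroxy-3,7-dimethyl-10-(propan-2-yl)cyclodeca-3,7-dien-1-yl (2E)-3-(4-hydroxyphenyl)prop-2-enoate (CNP0178839.1) | C/C1=C\[C@H](O)[C@H](C(C)C)[C@@H](OC(=O)/C=C/c2ccc(O)cc2)C/C(C)=C/CC1 | target

## Step count and risks

Total step count: 22. Longest linear sequence: 18 steps (steps 1–5, 7, 8, 11–19, 21, 22).

The three steps most likely to fail:

Step 18 (ring closure). Forming a ten-membered E,E-diene by SN2 at C3 competes with oligomerisation and with SN2′ attack. The fallback sets out from 26 and comes back at 28. Alcohol 26 is acylated with methyl chloroformate and pyridine to the allylic methyl carbonate F1. The ring is then closed by Tsuji–Trost allylic alkylation (Pd(PPh3)4, dppe = Ph2P(CH2)2PPh2, THF, 60 °C, slow addition). Zerovalent palladium ionises the carbonate, the methoxide released deprotonates the sulfone, and the carbanion attacks the less hindered C3 terminus of the π-allyl complex to give 28.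

Step 19 (desulfonylation). The π-allyl palladium intermediate could scramble the position or geometry of the C1=C10 alkene in the strained ring, and two reductions are asked of one reagent. The fallback sets out from 28 and comes back at 29. The benzoate is first removed with i-Bu2AlH (CH2Cl2, −78 °C) to give the hydroxy sulfone F2. The C–S bond is then cleaved by single-electron transfer with sodium amalgam Na(Hg) and Na2HPO4 in MeOH/THF at −20 °C, which involves no π-allyl metal species, and gives 29.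

Step 11 (ketone formation). The Weinreb carbonyl is flanked by the isopropyl-bearing carbon and a lithium alkoxide, so addition may be slow and enolisation or retro-aldol cleavage may intervene. The fallback sets out from 14 and comes back at 20. Amide 14 is silylated (TESOTf, 2,6-lutidine) to the triethylsilyl ether F3. This is reduced with i-Bu2AlH (−78 °C) to the less hindered aldehyde F4. Alkenyllithium 19 is added to give the allylic alcohols F5 (both C6 epimers, which does not matter). These are oxidised with Dess–Martin periodinane to the silylated enone F6. The triethylsilyl group is removed selectively (PPTS, MeOH, 0 °C) to return to 20.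

## Further compounds

F1 | step 18 | (2E,4S,5R,6S,8E)-10-(benzenesulfonyl)-4-(TBS-oxy)-1-[(methoxycarbonyl)oxy]-2,8-dimethyl-5-(propan-2-yl)deca-2,8-dien-6-yl benzoate | COC(=O)OC/C(C)=C/[C@H](O[Si](C)(C)C(C)(C)C)[C@H](C(C)C)[C@@H](OC(=O)c1ccccc1)C/C(C)=C/CS(=O)(=O)c1ccccc1
F2 | step 19 | (1S,3E,7E,9S,10R)-5-(benzenesulfonyl)-9-(TBS-oxy)-3,7-dimethyl-10-(propan-2-yl)cyclodeca-3,7-dien-1-ol (C5 epimers) | C/C1=C\[C@H](O[Si](C)(C)C(C)(C)C)[C@H](C(C)C)[C@@H](O)C/C(C)=C/C(S(=O)(=O)c2ccccc2)C1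
F3 | step 11 | (2R,3S,5E)-7-(TBS-oxy)-N-methoxy-N,5-dimethyl-2-(propan-2-yl)-3-[(triethylsilyl)oxy]hept-5-enamide | CON(C)C(=O)[C@H](C(C)C)[C@@H](O[Si](CC)(CC)CC)C/C(C)=C/CO[Si](C)(C)C(C)(C)C
F4 | step 11 | (2R,3S,5E)-7-(TBS-oxy)-5-methyl-2-(propan-2-yl)-3-[(triethylsilyl)oxy]hept-5-enal | O=C[C@H](C(C)C)[C@@H](O[Si](CC)(CC)CC)C/C(C)=C/CO[Si](C)(C)C(C)(C)C
F5 | step 11 | (2E,5S,6S,8E)-10-(TBS-oxy)-1-(PMB-oxy)-2,8-dimethyl-5-(propan-2-yl)-6-[(triethylsilyl)oxy]deca-2,8-dien-4-ol (C4 epimers) | COc1ccc(COC/C(C)=C/C(O)[C@H](C(C)C)[C@@H](O[Si](CC)(CC)CC)C/C(C)=C/CO[Si](C)(C)C(C)(C)C)cc1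
F6 | step 11 | (2E,5R,6S,8E)-10-(TBS-oxy)-1-(PMB-oxy)-2,8-dimethyl-5-(propan-2-yl)-6-[(triethylsilyl)oxy]deca-2,8-dien-4-one | COc1ccc(COC/C(C)=C/C(=O)[C@H](C(C)C)[C@@H](O[Si](CC)(CC)CC)C/C(C)=C/CO[Si](C)(C)C(C)(C)C)cc1
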